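The constants are made up, and the outcome is calculated.

Tuesday's flask and Thursday's differ in one charge, the incoming ligand, and with little complex to spare you want the yield counted first.

| flask | starting complex | incoming ligand | time |
|---|---|---|---|
| Tuesday's | 1.5 M | 1.80 M | 2.0 h |
| Thursday's | 1.5 M | 2.30 M | 2.0 h |

    starting complex + incoming ligand → leaving ligand + complex with one exchanged (k1 = 0.00220 L mol⁻¹ s⁻¹)
    complex with one exchanged + incoming ligand → leaving ligand + complex with two exchanged (k2 = 0.00185 L mol⁻¹ s⁻¹)
    leaving ligand + incoming ligand ⇌ idle adduct, settled at all times (K3 = 1.2 L mol⁻¹)
    2 incoming ligand → homo dimer (k4 = 1.61 × 10⁻⁴ L mol⁻¹ s⁻¹)

- part of the starting complex that has reacted at the end, Tuesday's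
- part of the starting complex that has reacted at the end, Thursday's
- what raising the concentration of incoming ligand from its lowest to its highest value here does to the part of the starting complex that has reacted (changes below 5 percentage points count as none) (it falls / it rises / no change)

- for leaving ligand the idle adduct is counted in
- a doubled species enters its step squared and goes two at a time
- run time (Tuesday's): 2.0 h

A complex can take 2 ligands, but Tuesday's charge offers 1.20 per complex, so the incoming ligand is the limiting reagent. With the ligand as charged, the starting complex has a half-life of 2.9 min by the first exchange alone, short against 2.0 h, so I count ligand, not time.

I count it two ways. From the complexes: both exchanges use the same ligand, so their split depends on how far the reaction has gone, not on time. With r = 0.841, the ratio of the second constant to the first, and m the share of starting complex left, the share with one exchanged is (m^r − m)/(1 − r). Suppose 25.0 % is left. Then 38.8 % has one exchanged, and the complexes have spent 1.11 ligands per charged complex.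

From the ligand: at the start the dimer step uses ligand at 0.176 of the first exchange's rate. That ratio shrinks as the ligand goes, so I take 0.5 of it over the run. This gives the ligand budget, the ligand per charged complex left for the complexes after the dimer's share: 1.09.

The two counts lie close. Setting the budget into the balance leaves 25.9 %, so I commit to 74.1 % reacted on Tuesday's. On Thursday's the budget is 1.36. A trial of 16.7 % left puts 34.6 % at one exchanged, which gives 85.3 % reacted. A second pass from that figure gives 84.5 %, and I commit to that, a rise of 10 percentage points.

The forecast says 73.2 % and 84.2 %, both lower than mine, and it rises, holding that “conversion is set by the ligand supply”.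

The flask gives 75.2 % on Tuesday's and 85.7 % on Thursday's, a change of 10 points: it rises. At 2.00 h Tuesday's complexes show 1.12 exchanges per charged complex against the budget of 1.09, with 0.0884 % of the incoming ligand still free and 0.00319 M of idle adduct. Now charge 0.60 M of starting complex, the rest as on Tuesday's. The budget becomes 2.34, above the 2 a complex can take, so the starting complex, not the ligand, should run out first. That flask holds 92.6 % as complex with two exchanged, and 99.1 % of its starting complex has reacted, with 7.40 % of the incoming ligand still free.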